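All runs are calculated for substances that don't exist; noise was put on by code.

Monday's run stood at 93.5 % at its last reading, and two chemists differ over what that level means for the two flasks asked about.

| flask | free monomer | protic impurity | initiator | temperature | remark | time |
|---|---|---|---|---|---|---|
| Saturday's | 0.50 M | 0.50 M | 2.5 mol% | 24 °C | run made earlier |  |
| Monday's | 0.50 M | 0.50 M | 3.8 mol% | 32 °C | run made earlier |  |
| Thursday's | 0.50 M | 0.75 M | 5 mol% | 24 °C | run made earlier |  |
| south-east | 0.50 M | 0.500 M | 5 mol% | 20 °C |  | 40 h |
| north-west | 0.50 M | 0.500 M | 5 mol% | 35 °C |  | 40 h |

| run | time / h | monomer in chains / % |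
|---|---|---|
| Saturday's | 2.00 | 20.4 |
| Saturday's | 4.00 | 36.6 |
| Saturday's | 10.0 | 66.3 |
| Saturday's | 25.0 | 89.2 |
| Monday's | 1.00 | 29.9 |
| Monday's | 2.00 | 49.5 |
| Monday's | 6.00 | 84.3 |
| Monday's | 15.0 | 93.5 |
| Thursday's | 3.00 | 38.0 |
| Thursday's | 8.00 | 70.1 |
| Thursday's | 15.0 | 87.1 |
| Thursday's | 25.0 | 91.1 |

(scatter of a reading: 0.5 percentage points)

* which flask leads in amount of monomer in chains, in percent of the free monomer charged ("all alike" within 1.5 percentage points) (south-east / north-west / all alike)
* how much monomer in chains is there at the end, in percent of the free monomer charged: south-east
* how much monomer in chains is there at the end, in percent of the free monomer charged: north-west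



Both agree that monomer in chains climbs towards a plateau and that the gap to it shrinks in a pseudo-first-order way, at a relaxation rate. They part over the plateau. The forecast's side holds that it moves with the flask: “The plateau therefore rises slightly with temperature, though weakly determined”. It gives 92.2 % for south-east and 94 % for north-west, so north-west leads by 1.8 percentage points, more than the margin.

I hold one plateau for both flasks, taken at Monday's last reading, and ask how far each has come. Against it, Saturday's reading at 10.0 h gives a relaxation rate of 0.123 /h, Thursday's at 8.00 h gives 0.173 /h, and Monday's at 2.00 h gives 0.377 /h. Thursday's 5 mol% of initiator against Saturday's 2.5 mol% goes with a rate 1.41 times as high, close to the square root of the loadings, 1.41. But Thursday's run also carried more protic impurity, so the square root is my assumption. With it, Monday's rate over Saturday's leaves a temperature factor of 2.48. Scaling that exponentially in temperature gives 0.111 /h for south-east and 0.607 /h for north-west.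

The logarithm of plateau over margin, divided by these rates, gives 37.2 h for south-east and 6.80 h for north-west. This is the crossing time: the moment a flask's gap to its plateau has shrunk to the margin, where control passes from rate to plateau. By this reckoning south-east crosses before 40 h, with a reckoned gap of 1.1 points at that time, so my own reckoning, unlike the forecast, says all alike.

The simulation gives all alike: south-east 93.9 %, north-west 94.8 %, 0.90 points apart.

    free monomer + growing radical → monomer in chains + growing radical, rate k1*[growing radical]*[free monomer] (k = 25100 /M/s, Ea = 34.0 kJ/mol)
    protic impurity + free monomer → quenched substrate (k = 1.79 × 10⁻⁵ /M/s, Ea = 88.0 kJ/mol)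
    2 growing radical → dead chain (k = 2.80 × 10⁸ /M/s, Ea = 8.00 kJ/mol)
    initiator → 2 initiating radical (k = 4.52 × 10⁻⁷ /s, Ea = 111 kJ/mol)
    free monomer + initiating radical → growing radical + monomer in chains (k = 87400 /M/s, Ea = 35.0 kJ/mol)
    (constants at 35 °C)

A north-west lead above the margin does stand earlier, before south-east's crossing time of 37.2 h: at 20.0 h, north-west holds 94.8 % of monomer in chains against 84.4 % in south-east. A neighbour flask like south-east but with 1.2 mol% of initiator has, by the square root, a reckoned crossing time of 76.0 h, later than 40 h. At 40.0 h that neighbour holds 81.0 % of monomer in chains, with 10.6 % of the charged free monomer still there.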